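## Retrosynthetic overview

1. The target comes from 5,4'-dihydroxy-3,8-dimethoxy-7-tosyloxyflavone by O-prenylation and then sulfonate cleavage. The 7-O is masked as a base-labile tosylate, and the 5-OH protects itself by chelation to the carbonyl.
2. That flavone comes from 4'-benzyloxy-3,5,8-trimethoxy-7-tosyloxyflavone by hydrogenolysis and then chelation-controlled cleavage of the peri 5-OMe.
3. Ring C is the only ring built. It closes after the fragment union, by cyclodehydration of a 2-methoxy-1,3-diketone. The key C–C bond (future C2–C3) is made by a crossed Claisen condensation between the enolate of the ring A ω-methoxyacetophenone and 4-benzyloxybenzoyl chloride (ring B).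
4. The ring A ketone comes from resorcinol. The C2 oxygen is set by directed ortho-metalation and borate oxidation, and the C5 oxygen by sterically governed C–H borylation and oxidation. The acyl group is set by a second ortho-metalation with a Weinreb amide. Symmetry fixes every position.
5. Rings A and B are bought as benzenes, and the 3-OMe is carried in from the Weinreb amide.

Assumption: the target has no stereocentre and no stereogenic double bond. It is achiral, so the given SMILES defines it fully and no enantioselective step is needed.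

## Route

Step 1
Reactants: 1 resorcinol (benzene-1,3-diol)
Product: 2 1,3-bis(methoxymethoxy)benzene
Conditions: NaH (2.4 equiv), DMF, 0 °C; MOMCl (2.4 equiv), 0 °C to rt
Reagents that add atoms: chloromethyl methyl ether (MOMCl), COCCl
Why: Williamson-type O-alkylation of the bis-phenoxide with the hard electrophile MOMCl gives the base-stable bis-acetal that directs the next lithiation.

Step 2
Reactants: 2 1,3-bis(methoxymethoxy)benzene
Product: 5 2,6-bis(methoxymethoxy)phenol, via aryllithium 3 (not isolated), via dimethyl arylboronate 4 (not isolated)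
Conditions: n-BuLi (1.1 equiv), THF, 0 °C to rt; B(OMe)3 (1.5 equiv), −78 °C to rt; AcOH, 30% H2O2, 0 °C to rt
Reagents that add atoms: n-butyllithium, [Li]CCCC (Li of 3); trimethyl borate, COB(OC)OC (B(OMe)2 of 4); hydrogen peroxide, OO (O of 5)
Why: In this directed ortho-metalation the two flanking OMOM groups jointly direct lithiation to C2, and borate trapping followed by peroxide oxidation (1,2-aryl shift from boron to oxygen) turns that C–Li bond into C–OH.

Step 3
Reactants: 5 2,6-bis(methoxymethoxy)phenol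
Product: 6 2-methoxy-1,3-bis(methoxymethoxy)benzene
Conditions: MeI (1.5 equiv), K2CO3 (2 equiv), acetone, reflux
Reagents that add atoms: iodomethane, CI
Why: Williamson ether synthesis on the only free phenol installs the methoxy group that ends as the 8-OMe.

Step 4
Reactants: 6 2-methoxy-1,3-bis(methoxymethoxy)benzene
Product: 8 4-methoxy-3,5-bis(methoxymethoxy)phenol, via pinacol boronate 7 (not isolated)
Conditions: [Ir(OMe)(cod)]2 (1.5 mol%), 4,4'-di-tert-butyl-2,2'-bipyridine (3 mol%), B2pin2 (0.6 equiv), THF, 80 °C; then 30% H2O2, 2 M NaOH, THF, 0 °C to rt; 1 M HCl to pH 6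
Reagents that add atoms: bis(pinacolato)diboron, CC1(C)OB(OC1(C)C)B1OC(C)(C)C(C)(C)O1 (Bpin of 7); hydrogen peroxide, OO (O of 8)
Why: Sterically governed iridium-catalysed C–H borylation takes the only ring C–H without an ortho substituent (para to OMe), and basic peroxide oxidation of the boronate gives the phenol with the 1,2,3,5-oxygen pattern.

Step 5
Reactants: 8 4-methoxy-3,5-bis(methoxymethoxy)phenol
Product: 9 2,5-dimethoxy-1,3-bis(methoxymethoxy)benzene
Conditions: MeI (1.5 equiv), K2CO3 (2 equiv), acetone, reflux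
Reagents that add atoms: iodomethane, CI
Why: Williamson ether synthesis gives the robust methyl ether that later serves as the protecting group of the 5-OH.

Step 6
Reactants: 9 2,5-dimethoxy-1,3-bis(methoxymethoxy)benzene; 10 N,2-dimethoxy-N-methylacetamide
Product: 12 1-[3,6-dimethoxy-2,4-bis(methoxymethoxy)phenyl]-2-methoxyethan-1-one, via aryllithium 11 (not isolated)
Conditions: n-BuLi (1.2 equiv), TMEDA (1.2 equiv), THF, 0 °C; 10 (1.3 equiv), −78 to 0 °C; then H2O
Reagents that add atoms: n-butyllithium, [Li]CCCC (Li of 11)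
Why: Directed ortho-metalation at one of the two equivalent ring C–H bonds (each flanked by OMOM and OMe) is followed by a Weinreb ketone synthesis, which stops at the ketone and brings in the future 3-OMe.

Step 7
Reactants: 12 1-[3,6-dimethoxy-2,4-bis(methoxymethoxy)phenyl]-2-methoxyethan-1-one
Product: 13 1-(2,4-dihydroxy-3,6-dimethoxyphenyl)-2-methoxyethan-1-one
Conditions: conc. HCl (cat.), MeOH, 50 °C
Reagents that add atoms: none
Why: Acid-catalysed acetal exchange removes both MOM groups, while the aryl methyl ethers and the α-methoxy ketone are inert.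

Step 8
Reactants: 13 1-(2,4-dihydroxy-3,6-dimethoxyphenyl)-2-methoxyethan-1-one
Product: 14 3-hydroxy-2,5-dimethoxy-4-(2-methoxyacetyl)phenyl 4-methylbenzenesulfonate
Conditions: TsCl (1.05 equiv), K2CO3 (1.5 equiv), acetone, rt to 40 °C
Reagents that add atoms: 4-toluenesulfonyl chloride, Cc1ccc(cc1)S(Cl)(=O)=O
Why: In this chemoselective O-sulfonylation the ortho OH is hydrogen-bonded to the ketone and flanked on both sides, so only the acidic para OH reacts, giving a group that tolerates amide base, acid, hydrogenolysis and Lewis acid.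

Step 9
Reactants: 15 4-(benzyloxy)benzoic acid
Product: 16 4-(benzyloxy)benzoyl chloride
Conditions: (COCl)2 (1.3 equiv), DMF (cat.), CH2Cl2, 0 °C to rt; evaporate
Reagents that add atoms: oxalyl chloride, ClC(=O)C(=O)Cl
Why: DMF-catalysed (Vilsmeier-type) activation forms the acid chloride under neutral, gas-evolving conditions that leave the benzyl ether untouched.

Step 10 (key step)
Reactants: 14 3-hydroxy-2,5-dimethoxy-4-(2-methoxyacetyl)phenyl 4-methylbenzenesulfonate; 16 4-(benzyloxy)benzoyl chloride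
Product: 18 4-{3-[4-(benzyloxy)phenyl]-2-methoxy-3-oxopropanoyl}-3-hydroxy-2,5-dimethoxyphenyl 4-methylbenzenesulfonate (racemic), via dilithium phenoxide-enolate 17 (not isolated)
Conditions: LiN(SiMe3)2 (3.3 equiv), THF, −78 to −20 °C; 16 (1.1 equiv), −78 °C to rt; 1 M HCl
Reagents that add atoms: lithium hexamethyldisilazide, [Li]N([Si](C)(C)C)[Si](C)(C)C (Li of 17)
Why: In this crossed Claisen condensation (acyl chloride variant) the enolate carbon of the dianion attacks the aroyl chloride and the third equivalent of base deprotonates the 1,3-diketone to make the step irreversible; the new CH(OMe) centre is racemic, enolisable and removed in step 11.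

Step 11
Reactants: 18 4-{3-[4-(benzyloxy)phenyl]-2-methoxy-3-oxopropanoyl}-3-hydroxy-2,5-dimethoxyphenyl 4-methylbenzenesulfonate
Product: 19 2-[4-(benzyloxy)phenyl]-3,5,8-trimethoxy-4-oxo-4H-chromen-7-yl 4-methylbenzenesulfonate
Conditions: H2SO4 (cat.), AcOH, 80 °C
Reagents that add atoms: none
Why: In this acid-catalysed cyclodehydration the only free phenol (next to the OMe) adds to the aroyl carbonyl and water is lost to close ring C, so the methoxy group can only end at C8.

Step 12
Reactants: 19 2-[4-(benzyloxy)phenyl]-3,5,8-trimethoxy-4-oxo-4H-chromen-7-yl 4-methylbenzenesulfonate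
Product: 20 2-(4-hydroxyphenyl)-3,5,8-trimethoxy-4-oxo-4H-chromen-7-yl 4-methylbenzenesulfonate
Conditions: H2 (1 atm), 10% Pd/C, THF–MeOH, rt
Reagents that add atoms: none
Why: Catalytic hydrogenolysis cleaves only the benzylic C–O bond, and the tetrasubstituted C2=C3 bond, the aryl sulfonate and the methyl ethers are not touched.

Step 13
Reactants: 20 2-(4-hydroxyphenyl)-3,5,8-trimethoxy-4-oxo-4H-chromen-7-yl 4-methylbenzenesulfonate
Product: 22 5-hydroxy-2-(4-hydroxyphenyl)-3,8-dimethoxy-4-oxo-4H-chromen-7-yl 4-methylbenzenesulfonate, via dichloroaluminium chelate 21 (not isolated)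
Conditions: AlCl3 (6 equiv), MeCN, 50 °C; then 2 M HCl, 50 °C
Reagents that add atoms: aluminium trichloride, Cl[Al](Cl)Cl (AlCl2 of 21)
Why: In this chelation-controlled ether cleavage AlCl3 binds the C4 carbonyl and the peri 5-OMe in a six-membered chelate and chloride removes that methyl group, whereas the 3-OMe (five-membered chelate) and the 8-OMe react much more slowly.

Step 14
Reactants: 22 5-hydroxy-2-(4-hydroxyphenyl)-3,8-dimethoxy-4-oxo-4H-chromen-7-yl 4-methylbenzenesulfonate; 23 1-bromo-3-methylbut-2-ene (prenyl bromide)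
Product: 24 5-hydroxy-3,8-dimethoxy-2-{4-[(3-methylbut-2-en-1-yl)oxy]phenyl}-4-oxo-4H-chromen-7-yl 4-methylbenzenesulfonate
Conditions: 23 (1.15 equiv), K2CO3 (1.3 equiv), acetone, 45 °C
Reagents that add atoms: none
Why: In this Williamson ether synthesis (SN2 on the allylic bromide) the 4'-OH is the only nucleophilic phenol, because the 5-OH is chelated to the carbonyl and the 7-O is masked as the sulfonate.

Step 15
Reactants: 24 5-hydroxy-3,8-dimethoxy-2-{4-[(3-methylbut-2-en-1-yl)oxy]phenyl}-4-oxo-4H-chromen-7-yl 4-methylbenzenesulfonate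
Product: 25 5,7-dihydroxy-3,8-dimethoxy-4'-prenyloxyflavone (target)
Conditions: 2 M NaOH (6 equiv), THF–H2O, 50 °C, N2; then 1 M HCl to pH 5, 0 °C
Reagents that add atoms: none
Why: Alkaline sulfonate hydrolysis (S–O cleavage) works because the 7-oxide, conjugated to the C4 carbonyl, is a good leaving group, while the prenyl and methyl ethers are base-stable and the cold, mild acidification spares the acid-labile prenyl ether.

## Compound list

1 | resorcinol (benzene-1,3-diol) | Oc1cccc(O)c1 | starting material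
2 | 1,3-bis(methoxymethoxy)benzene | COCOc1cccc(OCOC)c1 | intermediate
3 | [2,6-bis(methoxymethoxy)phenyl]lithium (not isolated) | [Li]c1c(OCOC)cccc1OCOC | intermediate
4 | dimethyl [2,6-bis(methoxymethoxy)phenyl]boronate (not isolated) | COB(OC)c1c(OCOC)cccc1OCOC | intermediate
5 | 2,6-bis(methoxymethoxy)phenol | COCOc1cccc(OCOC)c1O | intermediate
6 | 2-methoxy-1,3-bis(methoxymethoxy)benzene | COCOc1cccc(OCOC)c1OC | intermediate
7 | 2-[4-methoxy-3,5-bis(methoxymethoxy)phenyl]-4,4,5,5-tetramethyl-1,3,2-dioxaborolane (not isolated) | COCOc1cc(B2OC(C)(C)C(C)(C)O2)cc(OCOC)c1OC | intermediate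
8 | 4-methoxy-3,5-bis(methoxymethoxy)phenol | COCOc1cc(O)cc(OCOC)c1OC | intermediate
9 | 2,5-dimethoxy-1,3-bis(methoxymethoxy)benzene | COCOc1cc(OC)cc(OCOC)c1OC | intermediate
10 | N,2-dimethoxy-N-methylacetamide | COCC(=O)N(C)OC | starting material
11 | [3,6-dimethoxy-2,4-bis(methoxymethoxy)phenyl]lithium (not isolated) | [Li]c1c(OCOC)c(OC)c(OCOC)cc1OC | intermediate
12 | 1-[3,6-dimethoxy-2,4-bis(methoxymethoxy)phenyl]-2-methoxyethan-1-one | COCC(=O)c1c(OCOC)c(OC)c(OCOC)cc1OC | intermediate
13 | 1-(2,4-dihydroxy-3,6-dimethoxyphenyl)-2-methoxyethan-1-one | COCC(=O)c1c(O)c(OC)c(O)cc1OC | intermediate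
14 | 3-hydroxy-2,5-dimethoxy-4-(2-methoxyacetyl)phenyl 4-methylbenzenesulfonate | COCC(=O)c1c(O)c(OC)c(OS(=O)(=O)c2ccc(C)cc2)cc1OC | intermediate
15 | 4-(benzyloxy)benzoic acid | OC(=O)c1ccc(OCc2ccccc2)cc1 | starting material
16 | 4-(benzyloxy)benzoyl chloride | ClC(=O)c1ccc(OCc2ccccc2)cc1 | intermediate
17 | dilithium phenoxide-enolate of 14, drawn as the chelated Z enolate; the geometry has no consequence (not isolated) | [Li+].[Li+].CO/C=C(\[O-])c1c([O-])c(OC)c(OS(=O)(=O)c2ccc(C)cc2)cc1OC | intermediate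
18 | 4-{3-[4-(benzyloxy)phenyl]-2-methoxy-3-oxopropanoyl}-3-hydroxy-2,5-dimethoxyphenyl 4-methylbenzenesulfonate (racemic, enolisable CH(OMe)) | COC(C(=O)c1ccc(OCc2ccccc2)cc1)C(=O)c1c(O)c(OC)c(OS(=O)(=O)c2ccc(C)cc2)cc1OC | intermediate
19 | 2-[4-(benzyloxy)phenyl]-3,5,8-trimethoxy-4-oxo-4H-chromen-7-yl 4-methylbenzenesulfonate | COc1c(-c2ccc(OCc3ccccc3)cc2)oc2c(OC)c(OS(=O)(=O)c3ccc(C)cc3)cc(OC)c2c1=O | intermediate
20 | 2-(4-hydroxyphenyl)-3,5,8-trimethoxy-4-oxo-4H-chromen-7-yl 4-methylbenzenesulfonate | COc1c(-c2ccc(O)cc2)oc2c(OC)c(OS(=O)(=O)c3ccc(C)cc3)cc(OC)c2c1=O | intermediate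
21 | 5-O-dichloroaluminium chelate of 22, drawn with the 4'-OH free (not isolated) | COc1c(-c2ccc(O)cc2)oc2c(OC)c(OS(=O)(=O)c3ccc(C)cc3)cc(O[Al](Cl)Cl)c2c1=O | intermediate
22 | 5-hydroxy-2-(4-hydroxyphenyl)-3,8-dimethoxy-4-oxo-4H-chromen-7-yl 4-methylbenzenesulfonate | COc1c(-c2ccc(O)cc2)oc2c(OC)c(OS(=O)(=O)c3ccc(C)cc3)cc(O)c2c1=O | intermediate
23 | 1-bromo-3-methylbut-2-ene (prenyl bromide) | CC(C)=CCBr | starting material
24 | 5-hydroxy-3,8-dimethoxy-2-{4-[(3-methylbut-2-en-1-yl)oxy]phenyl}-4-oxo-4H-chromen-7-yl 4-methylbenzenesulfonate | COc1c(-c2ccc(OCC=C(C)C)cc2)oc2c(OC)c(OS(=O)(=O)c3ccc(C)cc3)cc(O)c2c1=O | intermediate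
25 | 5,7-dihydroxy-3,8-dimethoxy-4'-prenyloxyflavone (achiral) | COc1c(-c2ccc(OCC=C(C)C)cc2)oc2c(OC)c(O)cc(O)c2c1=O | target

## Step count and risks

Total step count: 15. Longest linear sequence: 14 (steps 1–8 and 10–15, from resorcinol). Step 9 is a one-step side branch.

**Step 10** is the step most likely to fail. O-acylation of the enolate, attack of the amide base on 16, or erosion of the sulfonate could lower the yield of the C-aroylation. The fallback sets out from 14 and 16 and comes back at 18. The chelated phenol of 14 is first esterified with 16 (Et3N, DMAP, CH2Cl2) to give 3,6-dimethoxy-2-(2-methoxyacetyl)-5-(tosyloxy)phenyl 4-(benzyloxy)benzoate F1. KOt-Bu in THF at 0 °C then shifts the aroyl group from oxygen to the α-carbon (Baker–Venkataraman rearrangement), which delivers 18.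

**Step 13** is the second risk. With a free 4'-OH a large excess of AlCl3 is needed, so the 3-OMe or the 8-OMe could be attacked as well. The fallback sets out from 19 and comes back at 22 by reversing the order of the two deprotections.
- The fully protected, CH2Cl2-soluble flavone 19 is treated with only 1.2 equiv of BCl3 (−78 to −10 °C).
- A single boron chelate then forms at the C4 carbonyl and the 5-OMe.
- This gives 2-[4-(benzyloxy)phenyl]-5-hydroxy-3,8-dimethoxy-4-oxo-4H-chromen-7-yl 4-methylbenzenesulfonate F2.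
- Hydrogenolysis (H2, 10% Pd/C) gives 22, and any benzyl ether already lost to BCl3 gives 22 directly.

**Step 15** is the third risk. With the 5-OH free, hot alkali could open ring C and let it reclose the other way, or the electron-rich product could be oxidised. The fallback sets out from 19 and comes back at 25. It exchanges the sulfonate for acetates so that the last step is a cold transesterification.
- Compound 19, whose 5-OMe blocks any alternative ring closure, is hydrolysed (2 M NaOH, THF–H2O) to 2-[4-(benzyloxy)phenyl]-7-hydroxy-3,5,8-trimethoxy-4H-chromen-4-one F3.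
- BCl3 (CH2Cl2, −78 to −10 °C) gives 2-[4-(benzyloxy)phenyl]-5,7-dihydroxy-3,8-dimethoxy-4H-chromen-4-one F4.
- Ac2O in pyridine with DMAP gives 2-[4-(benzyloxy)phenyl]-3,8-dimethoxy-4-oxo-4H-chromene-5,7-diyl diacetate F5.
- Hydrogenolysis in EtOAc gives 2-(4-hydroxyphenyl)-3,8-dimethoxy-4-oxo-4H-chromene-5,7-diyl diacetate F6.
- A Mitsunobu reaction with 3-methylbut-2-en-1-ol (PPh3, DIAD, THF, 0 °C) gives 3,8-dimethoxy-2-{4-[(3-methylbut-2-en-1-yl)oxy]phenyl}-4-oxo-4H-chromene-5,7-diyl diacetate F7.
- K2CO3 in MeOH at 0 °C removes both acetates to give 25.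

## Further compounds

F1 | step 10 | 3,6-dimethoxy-2-(2-methoxyacetyl)-5-(tosyloxy)phenyl 4-(benzyloxy)benzoate | COCC(=O)c1c(OC(=O)c2ccc(OCc3ccccc3)cc2)c(OC)c(OS(=O)(=O)c2ccc(C)cc2)cc1OC
F2 | step 13 | 2-[4-(benzyloxy)phenyl]-5-hydroxy-3,8-dimethoxy-4-oxo-4H-chromen-7-yl 4-methylbenzenesulfonate | COc1c(-c2ccc(OCc3ccccc3)cc2)oc2c(OC)c(OS(=O)(=O)c3ccc(C)cc3)cc(O)c2c1=O
F3 | step 15 | 2-[4-(benzyloxy)phenyl]-7-hydroxy-3,5,8-trimethoxy-4H-chromen-4-one | COc1c(-c2ccc(OCc3ccccc3)cc2)oc2c(OC)c(O)cc(OC)c2c1=O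
F4 | step 15 | 2-[4-(benzyloxy)phenyl]-5,7-dihydroxy-3,8-dimethoxy-4H-chromen-4-one | COc1c(-c2ccc(OCc3ccccc3)cc2)oc2c(OC)c(O)cc(O)c2c1=O
F5 | step 15 | 2-[4-(benzyloxy)phenyl]-3,8-dimethoxy-4-oxo-4H-chromene-5,7-diyl diacetate | COc1c(-c2ccc(OCc3ccccc3)cc2)oc2c(OC)c(OC(C)=O)cc(OC(C)=O)c2c1=O
F6 | step 15 | 2-(4-hydroxyphenyl)-3,8-dimethoxy-4-oxo-4H-chromene-5,7-diyl diacetate | COc1c(-c2ccc(O)cc2)oc2c(OC)c(OC(C)=O)cc(OC(C)=O)c2c1=O
F7 | step 15 | 3,8-dimethoxy-2-{4-[(3-methylbut-2-en-1-yl)oxy]phenyl}-4-oxo-4H-chromene-5,7-diyl diacetate | COc1c(-c2ccc(OCC=C(C)C)cc2)oc2c(OC)c(OC(C)=O)cc(OC(C)=O)c2c1=O
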